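## Retrosynthetic overview

1. The target comes from retro-Claisen methanolysis of a 2-oxabicyclo[2.2.1]heptane-3,5-dione, which reveals the γ-lactone and the methyl ester in one event.
2. The bicycle comes from a linear precursor by Cb–C4 bond formation: the enol of a β-keto-δ-lactone captures a fully conjugated C4–C12 polyenyl cation, released from a doubly allylic C10 carbinol.
3. The C10 carbinol is made by carbonyl addition (C10–C11), not cross-coupling: an alkenylalane from a 2-ethynyl-dihydropyran adds to a δ-lactone trienal.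
4. The dihydropyran is closed by O13→C17 allylic (SN2'-type) attack on a unit derived from a Sharpless 14,15-epoxide. The δ-lactone comes from an anti-aldol, propanoylation and intramolecular Claisen sequence.
5. Ring order: dihydropyran (step 4), δ-lactone (step 9), carbocycle of the bicycle, then γ-lactone by fragmentation (both in step 11).

Locants: C1 (ester carbon) to C18 (methyl on the pyran CH) follow the main chain of the target; Ca and Cb are the lactone carbonyl carbon and its CH(CH3) neighbour.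

Assumption: the biosynthesis is presumed to run from a linear polyene β-keto-δ-lactone through (a) vinylogous opening of a 14,15-epoxide by the C13 oxygen, (b) capture of the C4–C12 polyenyl cation by Cb to give the 2-oxabicyclo[2.2.1]heptane-3,5-dione, and (c) retro-Claisen methanolysis.

## Route

Step 1
Reactants: 1 (2E)-2-methylbut-2-enal; 2 2-(triphenylphosphoranylidene)propanal
Product: 3 (2E,4E)-2,4-dimethylhexa-2,4-dienal
Conditions: toluene, 110 °C, 24 h
Reagents that add atoms: none
Why: Wittig olefination with a stabilised formyl ylide gives the E-trisubstituted enal (the C13–C18 unit) under thermodynamic E control.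

Step 2
Reactants: 3 (2E,4E)-2,4-dimethylhexa-2,4-dienal; 4 ethynylmagnesium bromide
Product: 5 rac-(4E,6E)-4,6-dimethylocta-4,6-dien-1-yn-3-ol
Conditions: HC≡CMgBr (1.3 equiv), THF, −78 → 0 °C; H2O
Reagents that add atoms: none
Why: 1,2-Grignard addition to the enal installs C11–C12 as a terminal alkyne; C13 is formed racemic and is resolved in step 3.

Step 3
Reactants: 5 rac-(4E,6E)-4,6-dimethylocta-4,6-dien-1-yn-3-ol
Product: 7 (3S,4S,5R,6E)-3,4-dihydroxy-4,6-dimethyloct-6-en-1-yn-5-yl benzoate, via epoxy alcohol 6 (not isolated)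
Conditions: Ti(OiPr)4 (0.1 equiv), L-(+)-diisopropyl tartrate (0.15 equiv), t-BuOOH (0.6 equiv), 4 Å molecular sieves, CH2Cl2, −20 °C; then Ti(OiPr)4 (1.5 equiv), PhCO2H (1.5 equiv), 0 → 23 °C
Reagents that add atoms: tert-butyl hydroperoxide, CC(C)(C)OO; benzoic acid, O=C(O)c1ccccc1
Why: Sharpless asymmetric epoxidation with kinetic resolution epoxidises only (S)-5 at the allylic C14=C15 bond to the anti (erythro) epoxy alcohol (sets C13 and C14, at most 50 % yield), and the Ti(OiPr)4-mediated C3-selective opening by benzoate then inverts the allylic C15, placing the leaving group where step 4 needs it.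

Step 4
Reactants: 7 (3S,4S,5R,6E)-3,4-dihydroxy-4,6-dimethyloct-6-en-1-yn-5-yl benzoate
Product: 8 (2S,3R,6S)-2-ethynyl-3,5,6-trimethyl-3,6-dihydro-2H-pyran-3-ol
Conditions: Pd2(dba)3·CHCl3 (2.5 mol %), PPh3 (15 mol %), THF, 40 °C
Reagents that add atoms: none
Why: Tsuji–Trost allylic etherification with zerovalent palladium ionises the C15 benzoate with inversion and the C13 hydroxyl attacks C17 anti to the metal (attack at C15 would give an oxetane), so the net syn 1,3-transfer from the (15R) benzoate through the E-16,17 alkene sets (17S) and the 2,6-trans dihydropyran.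

Step 5
Reactants: 9 (2E)-4,4-dimethoxybut-2-enal; 10 (triphenylphosphoranylidene)acetaldehyde
Product: 11 (2E,4E)-6,6-dimethoxyhexa-2,4-dienal
Conditions: 9 (1.5 equiv), toluene, 50 °C
Reagents that add atoms: none
Why: Wittig two-carbon homologation with a stabilised ylide is E-selective, and the excess of 9 limits a second homologation.

Step 6
Reactants: 11 (2E,4E)-6,6-dimethoxyhexa-2,4-dienal; 2 2-(triphenylphosphoranylidene)propanal
Product: 12 (2E,4E,6E)-8,8-dimethoxy-2-methylocta-2,4,6-trienal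
Conditions: toluene, 90 °C
Reagents that add atoms: none
Why: A second E-selective Wittig olefination installs the C4 methyl-bearing alkene and leaves C3 as the free aldehyde and C10 as the acetal.

Step 7
Reactants: 12 (2E,4E,6E)-8,8-dimethoxy-2-methylocta-2,4,6-trienal; 13 (4S)-4-benzyl-3-propanoyl-1,3-oxazolidin-2-one
Product: 15 (4S)-4-benzyl-3-[(2R,3S,4E,6E,8E)-3-hydroxy-10,10-dimethoxy-2,4-dimethyldeca-4,6,8-trienoyl]-1,3-oxazolidin-2-one, via silyl ether 14 (not isolated)
Conditions: MgCl2 (0.2 equiv), Et3N (2 equiv), Me3SiCl (1.5 equiv), EtOAc, 23 °C; then CF3CO2H (cat.), MeOH, 0 °C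
Reagents that add atoms: chlorotrimethylsilane, C[Si](C)(C)Cl (its silyl group is carried only by 14 and is removed again in the methanol stage)
Why: Evans magnesium-halide-catalysed anti-aldol of the chelated Z-enolate, attacked on the face remote from benzyl by the non-enolisable enal, sets C2 (R) and C3 (S); methanolysis removes the silyl ether while the dimethyl acetal survives in anhydrous methanol.

Step 8
Reactants: 15 (4S)-4-benzyl-3-[(2R,3S,4E,6E,8E)-3-hydroxy-10,10-dimethoxy-2,4-dimethyldeca-4,6,8-trienoyl]-1,3-oxazolidin-2-one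
Product: 16 (2R,3S,4E,6E,8E)-1-[(4S)-4-benzyl-2-oxo-1,3-oxazolidin-3-yl]-10,10-dimethoxy-2,4-dimethyl-1-oxodeca-4,6,8-trien-3-yl propanoate
Conditions: (EtCO)2O (1.5 equiv), Et3N (2 equiv), DMAP (0.1 equiv), CH2Cl2, 0 → 23 °C
Reagents that add atoms: propanoic anhydride, CCC(=O)OC(=O)CC
Why: DMAP-catalysed O-acylation brings in the Ca/Cb propanoate unit without touching the stereocentres.

Step 9
Reactants: 16 (2R,3S,4E,6E,8E)-1-[(4S)-4-benzyl-2-oxo-1,3-oxazolidin-3-yl]-10,10-dimethoxy-2,4-dimethyl-1-oxodeca-4,6,8-trien-3-yl propanoate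
Product: 18 (2E,4E,6E)-7-[(2S,3R)-4-hydroxy-3,5-dimethyl-6-oxo-3,6-dihydro-2H-pyran-2-yl]octa-2,4,6-trienal, via lactone acetal 17 (not isolated)
Conditions: LiN(SiMe3)2 (3 equiv), THF, −78 °C; then 1 M HCl, THF, 0 °C
Reagents that add atoms: water, O
Why: Intramolecular Claisen (Dieckmann-type) condensation of the propanoate enolate onto the imide carbonyl expels the oxazolidinone and closes the β-keto-δ-lactone with C2 and C3 unchanged (trans-5,6 is also the thermodynamic arrangement), and the acid work-up unmasks the C10 aldehyde.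

Step 10
Reactants: 8 (2S,3R,6S)-2-ethynyl-3,5,6-trimethyl-3,6-dihydro-2H-pyran-3-ol; 18 (2E,4E,6E)-7-[(2S,3R)-4-hydroxy-3,5-dimethyl-6-oxo-3,6-dihydro-2H-pyran-2-yl]octa-2,4,6-trienal
Product: 19 (5R,6S)-4-hydroxy-6-[(2E,4E,6E,8RS,9E)-8-hydroxy-10-[(2S,3R,6S)-3-hydroxy-3,5,6-trimethyl-3,6-dihydro-2H-pyran-2-yl]undeca-2,4,6,9-tetraen-2-yl]-3,5-dimethyl-5,6-dihydro-2H-pyran-2-one
Conditions: 8, AlMe3 (3 equiv), Cp2ZrCl2 (0.25 equiv), H2O (1 equiv), CH2Cl2, −20 °C; then 18 (premixed with AlMe3, 1 equiv), −20 → 0 °C; pH 7 buffer; used crude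
Reagents that add atoms: trimethylaluminium, C[Al](C)C
Why: Negishi zirconium-catalysed syn-carboalumination puts the methyl on C12 and aluminium on C11 (E-alkene), and the alkenylalane adds 1,2 to the trienal while the acidic lactone is masked as its aluminium enolate; the new C10 stereocentre is irrelevant because it is ionised in step 11.

Step 11
Reactants: 19 (5R,6S)-4-hydroxy-6-[(2E,4E,6E,8RS,9E)-8-hydroxy-10-[(2S,3R,6S)-3-hydroxy-3,5,6-trimethyl-3,6-dihydro-2H-pyran-2-yl]undeca-2,4,6,9-tetraen-2-yl]-3,5-dimethyl-5,6-dihydro-2H-pyran-2-one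
Product: 21 methyl (2R)-2-[(2S,3R,4R)-3-[(1E,3E,5E,7E)-8-[(2S,3R,6S)-3-hydroxy-3,5,6-trimethyl-3,6-dihydro-2H-pyran-2-yl]nona-1,3,5,7-tetraen-1-yl]-3,4-dimethyl-5-oxooxolan-2-yl]propanoate (the target), via bicyclic dione 20 (not isolated)
Conditions: (+)-10-camphorsulfonic acid (0.1 equiv), 4 Å molecular sieves, CH2Cl2 (2 mM), −40 → 0 °C; then MeOH, K2CO3 (0.3 equiv), 0 °C
Reagents that add atoms: methanol, CO
Why: Proposed new method: acid ionises the doubly allylic C10 carbinol to the conjugated C4–C12 nonatetraenyl cation (the cation the presumed biosynthesis reaches by epoxide opening), and C4 is the only terminus the tethered enol carbon Cb can reach (five-membered ring; O-alkylation would give anti-Bredt bicycles), so irreversible C-alkylation gives the 2-oxabicyclo[2.2.1]heptane-3,5-dione with an all-E tetraene and the polyene syn to the O–C(=O) bridge (C5–H over the ring oxygen, least 1,3-allylic strain; sets C4 R), after which methoxide adds to the strained non-enolisable ketone, retro-Claisen cleavage of C1–Cb releases the γ-lactone enolate and protonation anti to the C3 side chain sets Cb (R); the closest known reaction types are Brønsted-acid SN1 alkylation of 1,3-dicarbonyls by allylic alcohols, acid-mediated closure of β-keto-δ-lactones onto allyl cations to this same bicycle, and retro-Claisen alcoholysis of non-enolisable β-diketones.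

## Compound list

1 | (2E)-2-methylbut-2-enal (tiglic aldehyde) | O=C/C(C)=C/C | starting material
2 | 2-(triphenylphosphoranylidene)propanal | CC(C=O)=P(c1ccccc1)(c1ccccc1)c1ccccc1 | starting material
3 | (2E,4E)-2,4-dimethylhexa-2,4-dienal | O=C/C(C)=C/C(C)=C/C | intermediate
4 | ethynylmagnesium bromide | C#C[Mg]Br | starting material
5 | rac-(4E,6E)-4,6-dimethylocta-4,6-dien-1-yn-3-ol | C#CC(O)/C(C)=C/C(C)=C/C | intermediate
6 | (1S)-1-[(2S,3S)-3-[(2E)-but-2-en-2-yl]-2-methyloxiran-2-yl]prop-2-yn-1-ol | C#C[C@H](O)[C@]1(C)O[C@H]1/C(C)=C/C | intermediate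
7 | (3S,4S,5R,6E)-3,4-dihydroxy-4,6-dimethyloct-6-en-1-yn-5-yl benzoate | C#C[C@H](O)[C@](C)(O)[C@H](OC(=O)c1ccccc1)/C(C)=C/C | intermediate
8 | (2S,3R,6S)-2-ethynyl-3,5,6-trimethyl-3,6-dihydro-2H-pyran-3-ol | C#C[C@@H]1O[C@@H](C)C(C)=C[C@@]1(C)O | intermediate
9 | (2E)-4,4-dimethoxybut-2-enal (fumaraldehyde mono(dimethyl acetal)) | O=C/C=C/C(OC)OC | starting material
10 | (triphenylphosphoranylidene)acetaldehyde | O=CC=P(c1ccccc1)(c1ccccc1)c1ccccc1 | starting material
11 | (2E,4E)-6,6-dimethoxyhexa-2,4-dienal | O=C/C=C/C=C/C(OC)OC | intermediate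
12 | (2E,4E,6E)-8,8-dimethoxy-2-methylocta-2,4,6-trienal | O=C/C(C)=C/C=C/C=C/C(OC)OC | intermediate
13 | (4S)-4-benzyl-3-propanoyl-1,3-oxazolidin-2-one | CCC(=O)N1[C@@H](Cc2ccccc2)COC1=O | starting material
14 | (4S)-4-benzyl-3-[(2R,3S,4E,6E,8E)-10,10-dimethoxy-2,4-dimethyl-3-(trimethylsilyloxy)deca-4,6,8-trienoyl]-1,3-oxazolidin-2-one | COC(OC)/C=C/C=C/C=C(\C)[C@@H](O[Si](C)(C)C)[C@@H](C)C(=O)N1[C@@H](Cc2ccccc2)COC1=O | intermediate
15 | (4S)-4-benzyl-3-[(2R,3S,4E,6E,8E)-3-hydroxy-10,10-dimethoxy-2,4-dimethyldeca-4,6,8-trienoyl]-1,3-oxazolidin-2-one | COC(OC)/C=C/C=C/C=C(\C)[C@@H](O)[C@@H](C)C(=O)N1[C@@H](Cc2ccccc2)COC1=O | intermediate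
16 | (2R,3S,4E,6E,8E)-1-[(4S)-4-benzyl-2-oxo-1,3-oxazolidin-3-yl]-10,10-dimethoxy-2,4-dimethyl-1-oxodeca-4,6,8-trien-3-yl propanoate | COC(OC)/C=C/C=C/C=C(\C)[C@@H](OC(=O)CC)[C@@H](C)C(=O)N1[C@@H](Cc2ccccc2)COC1=O | intermediate
17 | (5R,6S)-6-[(2E,4E,6E)-8,8-dimethoxyocta-2,4,6-trien-2-yl]-4-hydroxy-3,5-dimethyl-5,6-dihydro-2H-pyran-2-one (enol form of the β-keto-δ-lactone) | O=C1O[C@H](/C(C)=C/C=C/C=C/C(OC)OC)[C@@H](C)C(O)=C1C | intermediate
18 | (2E,4E,6E)-7-[(2S,3R)-4-hydroxy-3,5-dimethyl-6-oxo-3,6-dihydro-2H-pyran-2-yl]octa-2,4,6-trienal | O=C1O[C@H](/C(C)=C/C=C/C=C/C=O)[C@@H](C)C(O)=C1C | intermediate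
19 | (5R,6S)-4-hydroxy-6-[(2E,4E,6E,8RS,9E)-8-hydroxy-10-[(2S,3R,6S)-3-hydroxy-3,5,6-trimethyl-3,6-dihydro-2H-pyran-2-yl]undeca-2,4,6,9-tetraen-2-yl]-3,5-dimethyl-5,6-dihydro-2H-pyran-2-one | O=C1O[C@H](/C(C)=C/C=C/C=C/C(O)/C=C(\C)[C@@H]2O[C@@H](C)C(C)=C[C@@]2(C)O)[C@@H](C)C(O)=C1C | intermediate
20 | (1S,4S,6R,7R)-7-[(1E,3E,5E,7E)-8-[(2S,3R,6S)-3-hydroxy-3,5,6-trimethyl-3,6-dihydro-2H-pyran-2-yl]nona-1,3,5,7-tetraen-1-yl]-4,6,7-trimethyl-2-oxabicyclo[2.2.1]heptane-3,5-dione | O=C1[C@H](C)[C@@H]2OC(=O)[C@@]1(C)[C@@]2(C)/C=C/C=C/C=C/C=C(\C)[C@@H]3O[C@@H](C)C(C)=C[C@@]3(C)O | intermediate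
21 | methyl (2R)-2-[(2S,3R,4R)-3-[(1E,3E,5E,7E)-8-[(2S,3R,6S)-3-hydroxy-3,5,6-trimethyl-3,6-dihydro-2H-pyran-2-yl]nona-1,3,5,7-tetraen-1-yl]-3,4-dimethyl-5-oxooxolan-2-yl]propanoate | COC(=O)[C@H](C)[C@@H]1OC(=O)[C@H](C)[C@@]1(C)/C=C/C=C/C=C/C=C(\C)[C@@H]1O[C@@H](C)C(C)=C[C@@]1(C)O | target

## Step count and risks

Total step count: 11. Longest linear sequence: 7 steps (steps 5 to 11, from 9); the pyran branch is 6 steps (steps 1 to 4, then 10 and 11).

The three steps most likely to fail:

**Step 11.** The risks are the face of C4 attacked by Cb, side reactions of the long polyenyl cation, and the face of protonation at Cb. The fallback replaces the Brønsted-acid cation by a palladium-bound polyenyl unit under neutral conditions. It sets out from 19, which is treated with methyl chloroformate and pyridine (CH2Cl2, −20 °C) to give the bis(methyl carbonate) F1, acylated at the enol oxygen and the C10 oxygen. With Pd2(dba)3 and a chiral diphosphine (DACH-phenyl Trost ligand, both enantiomers screened) in THF at 0 °C, zerovalent palladium ionises the C10 carbonate. The methoxide released on decarboxylation cleaves the enol carbonate, and the resulting soft enolate attacks the C4 terminus, with the ligand controlling the face. This comes back to the route at 20, which is carried through the methanol stage of step 11.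

**Step 10.** The risks are methyl transfer from aluminium to the aldehyde and interference by the acidic lactone. The fallback changes the carbon nucleophile. It sets out from 8, which is carboaluminated as before and then quenched with iodine to give (2S,3R,6S)-2-[(1E)-1-iodoprop-1-en-2-yl]-3,5,6-trimethyl-3,6-dihydro-2H-pyran-3-ol F2. A Nozaki–Hiyama–Kishi coupling of this iodide with 18 (CrCl2, 4 equiv; NiCl2, 1 mol %; DMSO/THF, 23 °C) tolerates the free hydroxyls and the enol. It comes back to the route at 19.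

**Step 4.** The risks are β-hydride elimination of the allylpalladium intermediate, closure through the tertiary oxygen to a 2,5-dihydrofuran, and stereochemical leakage. The fallback avoids an allylpalladium intermediate. It sets out from 7, which is debenzoylated (K2CO3, MeOH, 0 °C) to (3S,4S,5R,6E)-4,6-dimethyloct-6-en-1-yne-3,4,5-triol F3. Divalent palladium (PdCl2(MeCN)2, 10 mol %, THF, 0 °C) then effects a stereospecific syn SN2' cyclodehydration with 1,3-chirality transfer from C15 to C17. It comes back to the route at 8.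

## Further compounds

F1 | step 11 | (5R,6S)-6-[(2E,4E,6E,8RS,9E)-10-[(2S,3R,6S)-3-hydroxy-3,5,6-trimethyl-3,6-dihydro-2H-pyran-2-yl]-8-(methoxycarbonyloxy)undeca-2,4,6,9-tetraen-2-yl]-3,5-dimethyl-2-oxo-5,6-dihydro-2H-pyran-4-yl methyl carbonate | O=C1O[C@H](/C(C)=C/C=C/C=C/C(OC(=O)OC)/C=C(\C)[C@@H]2O[C@@H](C)C(C)=C[C@@]2(C)O)[C@@H](C)C(OC(=O)OC)=C1C
F2 | step 10 | (2S,3R,6S)-2-[(1E)-1-iodoprop-1-en-2-yl]-3,5,6-trimethyl-3,6-dihydro-2H-pyran-3-ol | I/C=C(\C)[C@@H]1O[C@@H](C)C(C)=C[C@@]1(C)O
F3 | step 4 | (3S,4S,5R,6E)-4,6-dimethyloct-6-en-1-yne-3,4,5-triol | C#C[C@H](O)[C@](C)(O)[C@H](O)/C(C)=C/C
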